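**Retrosynthetic overview**
The strategy rests on the mirror symmetry of ring A: every carbon from C5 to C8a carries oxygen (O1 and 5-OH flank C4a, 6-OMe and 8-OMe flank the 7-oxygen), so ring A can be excised as a symmetric resorcinol whose single C-H is the future C4a.
Key disconnections are C4–C4a (C-acylation) and O1–C2 (cyclodehydration); they release C2, C3 (with its OMe), C4 and ring B together as one alpha-methoxy aroylketene, generated thermally from a beta-keto ester.
The ring A partner comes from syringol (benzylation, double bromination, double borylation, oxidation); the ring B partner comes from 2,4-dimethoxybenzaldehyde (Dakin-type oxidation, benzylation, formylation, aldol addition, oxidation).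
Rings A and B are purchased benzenes; pyranone ring C is the only ring built and is closed in the fragment union, after which only the removal of two benzyl ethers remains.

Key step: step 10

Remark on the chemistry: the target has no stereocentre, so 13 and 14 are used as racemates; resorcinol 5 is assumed to be air-sensitive and is handled under argon and used promptly.

Step 1
Reactants: 1 2,6-dimethoxyphenol (syringol)
Product: 2 2-(benzyloxy)-1,3-dimethoxybenzene
Conditions: BnBr, K2CO3, DMF, 60 °C
Reagents that add atoms: benzyl bromide, BrCc1ccccc1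
Why: Williamson ether synthesis, in which the phenoxide of 1, although flanked by two methoxy groups, should be alkylated cleanly by the reactive benzylic bromide in a polar aprotic solvent.

Step 2
Reactants: 2 2-(benzyloxy)-1,3-dimethoxybenzene
Product: 3 3-(benzyloxy)-1,5-dibromo-2,4-dimethoxybenzene
Conditions: N-bromosuccinimide (2.1 equiv), MeCN, 0 °C to rt, dark
Reagents that add atoms: N-bromosuccinimide, O=C1CCC(=O)N1Br
Why: Electrophilic aromatic bromination, in which the two equivalent positions ortho to one methoxy group and para to the other are far more activated than the position para to the twisted central benzyloxy group, so two equivalents of reagent should give the symmetric dibromide.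

Step 3
Reactants: 3 3-(benzyloxy)-1,5-dibromo-2,4-dimethoxybenzene
Product: 4 2,2'-[5-(benzyloxy)-4,6-dimethoxy-1,3-phenylene]bis(4,4,5,5-tetramethyl-1,3,2-dioxaborolane)
Conditions: B2pin2 (2.5 equiv), Pd(dppf)Cl2 (5 mol%), KOAc, dioxane, 90 °C, Ar
Reagents that add atoms: bis(pinacolato)diboron, CC1(C)OB(OC1(C)C)B1OC(C)(C)C(C)(C)O1
Why: Miyaura borylation, in which zerovalent palladium formed from Pd(dppf)Cl2 inserts into each aryl C-Br bond and the acetate-ligated arylpalladium species transmetalates with the diboron reagent, the benzyl and methyl ethers being inert.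

Step 4
Reactants: 4 2,2'-[5-(benzyloxy)-4,6-dimethoxy-1,3-phenylene]bis(4,4,5,5-tetramethyl-1,3,2-dioxaborolane)
Product: 5 5-(benzyloxy)-4,6-dimethoxybenzene-1,3-diol
Conditions: 30% aq. H2O2, aq. NaOH, THF, 0 °C, Ar; then dilute HCl
Reagents that add atoms: hydrogen peroxide, OO
Why: Oxidation of arylboronates, in which hydroperoxide adds to boron, the aryl group migrates from boron to oxygen at the same ring carbon and hydrolysis frees both phenols, the cold, oxygen-free conditions sparing the electron-rich product.

Step 5
Reactants: 6 2,4-dimethoxybenzaldehyde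
Product: 8 2,4-dimethoxyphenol, via 2,4-dimethoxyphenyl formate 7 (not isolated)
Conditions: mCPBA, CH2Cl2, 0 °C to rt; then NaOH, MeOH/H2O, rt; acidify
Reagents that add atoms: meta-chloroperoxybenzoic acid (mCPBA), O=C(OO)c1cccc(Cl)c1
Why: Baeyer-Villiger oxidation in its Dakin-type variant, in which the electron-rich aryl group migrates in preference to hydrogen and the resulting aryl formate is saponified in the same flask.

Step 6
Reactants: 8 2,4-dimethoxyphenol
Product: 9 1-(benzyloxy)-2,4-dimethoxybenzene
Conditions: BnBr, K2CO3, acetone, reflux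
Reagents that add atoms: benzyl bromide, BrCc1ccccc1
Why: Williamson ether synthesis on an unhindered phenoxide, which also protects the oxidation-prone phenol before the electrophilic formylation.

Step 7
Reactants: 9 1-(benzyloxy)-2,4-dimethoxybenzene
Product: 11 5-(benzyloxy)-2,4-dimethoxybenzaldehyde, via aryl iminium chloride 10 (not isolated)
Conditions: POCl3, DMF, 0 to 70 °C; then aq. NaOAc
Reagents that add atoms: N,N-dimethylformamide, CN(C)C=O; water, O
Why: Vilsmeier-Haack formylation, in which the chloroiminium electrophile attacks the carbon para to the 2-methoxy and ortho to the 4-methoxy group (the carbon between the two methoxy groups is hindered and the one next to the benzyloxy group is meta to both) and aqueous hydrolysis of the iminium gives the aldehyde.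

Step 8
Reactants: 11 5-(benzyloxy)-2,4-dimethoxybenzaldehyde; 12 ethyl methoxyacetate
Product: 13 ethyl 3-[5-(benzyloxy)-2,4-dimethoxyphenyl]-3-hydroxy-2-methoxypropanoate (racemic mixture of diastereomers)
Conditions: LiN(iPr)2, THF, −78 °C, 12 then 11; aq. NH4Cl
Reagents that add atoms: none
Why: Aldol addition of the preformed lithium ester enolate to a non-enolisable aldehyde, in which the two new stereocentres are formed without control, harmlessly so because one is oxidised in step 9 and the other becomes sp2 carbon in step 10.

Step 9
Reactants: 13 ethyl 3-[5-(benzyloxy)-2,4-dimethoxyphenyl]-3-hydroxy-2-methoxypropanoate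
Product: 14 ethyl 3-[5-(benzyloxy)-2,4-dimethoxyphenyl]-2-methoxy-3-oxopropanoate (racemic)
Conditions: Dess-Martin periodinane, CH2Cl2, rt
Reagents that add atoms: none
Why: Dess-Martin oxidation, in which ligand exchange at hypervalent iodine and elimination convert the benzylic secondary alcohol into the ketone under neutral conditions that leave the ester, the ethers and the acidic alpha carbon alone.

Step 10
Reactants: 5 5-(benzyloxy)-4,6-dimethoxybenzene-1,3-diol; 14 ethyl 3-[5-(benzyloxy)-2,4-dimethoxyphenyl]-2-methoxy-3-oxopropanoate
Product: 17 7-(benzyloxy)-2-[5-(benzyloxy)-2,4-dimethoxyphenyl]-5-hydroxy-3,6,8-trimethoxy-4H-chromen-4-one, via alpha-methoxy aroylketene 15 (not isolated), via ortho-hydroxyaryl 1,3-diketone 16 (not isolated)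
Conditions: Ph2O, 200–220 °C (microwave or sand bath), Ar stream to remove EtOH, 14 (1.3 equiv) added in portions, no acid
Reagents that add atoms: none
Why: Proposed new method: on heating, the enol of 14 should expel ethanol through a six-membered transition state to give acylketene 15, whose ketene carbon acylates the lone ring C-H of 5 to form the C4–C4a bond and diketone 16, any aryl ester formed at oxygen reverting to ketene and phenol at this temperature. One of the two equivalent ortho OH groups of 16 then adds to the aroyl carbonyl in a 6-exo-trig closure (O1–C2 bond), and loss of water aromatises pyranone ring C, the only ring closed here. The closest known reaction type is the solvent-free thermal condensation of phloroglucinol with ethyl aroylacetates to 5,7-dihydroxyflavones through aroylketenes, a neutral relative of the Simonis chromone synthesis; the extension lies in the alpha-methoxy group on the ketene and in a resorcinol bearing three further oxygen substituents. No stereocentre is created, since the stereogenic carbon of 14 ends as sp2 C3. The step requires C-acylation and chromone closure rather than O-acylation and Pechmann-type coumarin closure, which is expected because O-acylation is reversible without acid whereas cyclodehydration is not, and the electron-rich, ortho-substituted aroyl ketone is a poor partner for the acid-dependent coumarin pathway. Regiochemistry needs no control because 5 is mirror-symmetric with one C-H between two equivalent OH groups, and the OH that is left ends as the hydrogen-bonded 5-OH.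

Step 11
Reactants: 17 7-(benzyloxy)-2-[5-(benzyloxy)-2,4-dimethoxyphenyl]-5-hydroxy-3,6,8-trimethoxy-4H-chromen-4-one
Product: 18 5,7-dihydroxy-2-(5-hydroxy-2,4-dimethoxyphenyl)-3,6,8-trimethoxy-4H-chromen-4-one (target)
Conditions: H2 (1 atm), 10% Pd/C, EtOAc/MeOH, rt
Reagents that add atoms: none
Why: Catalytic hydrogenolysis of benzyl aryl ethers, in which both benzylic C-O bonds are cleaved on palladium at ambient pressure while the methyl ethers, the chromone carbonyl and the tetrasubstituted C2–C3 double bond should stay untouched.

**Compound list**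
1 | 2,6-dimethoxyphenol (syringol) | COc1cccc(OC)c1O | starting material
2 | 2-(benzyloxy)-1,3-dimethoxybenzene | COc1cccc(OC)c1OCc1ccccc1 | intermediate
3 | 3-(benzyloxy)-1,5-dibromo-2,4-dimethoxybenzene | COc1c(Br)cc(Br)c(OC)c1OCc1ccccc1 | intermediate
4 | 2,2'-[5-(benzyloxy)-4,6-dimethoxy-1,3-phenylene]bis(4,4,5,5-tetramethyl-1,3,2-dioxaborolane) | COc1c(B2OC(C)(C)C(C)(C)O2)cc(B2OC(C)(C)C(C)(C)O2)c(OC)c1OCc1ccccc1 | intermediate
5 | 5-(benzyloxy)-4,6-dimethoxybenzene-1,3-diol | COc1c(O)cc(O)c(OC)c1OCc1ccccc1 | intermediate
6 | 2,4-dimethoxybenzaldehyde | COc1ccc(C=O)c(OC)c1 | starting material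
7 | 2,4-dimethoxyphenyl formate (not isolated) | COc1ccc(OC=O)c(OC)c1 | intermediate
8 | 2,4-dimethoxyphenol | COc1ccc(O)c(OC)c1 | intermediate
9 | 1-(benzyloxy)-2,4-dimethoxybenzene | COc1ccc(OCc2ccccc2)c(OC)c1 | intermediate
10 | N-{[5-(benzyloxy)-2,4-dimethoxyphenyl]methylidene}-N-methylmethanaminium chloride (not isolated) | COc1cc(OC)c(OCc2ccccc2)cc1C=[N+](C)C.[Cl-] | intermediate
11 | 5-(benzyloxy)-2,4-dimethoxybenzaldehyde | COc1cc(OC)c(OCc2ccccc2)cc1C=O | intermediate
12 | ethyl methoxyacetate | CCOC(=O)COC | starting material
13 | ethyl 3-[5-(benzyloxy)-2,4-dimethoxyphenyl]-3-hydroxy-2-methoxypropanoate (racemic mixture of diastereomers) | CCOC(=O)C(OC)C(O)c1cc(OCc2ccccc2)c(OC)cc1OC | intermediate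
14 | ethyl 3-[5-(benzyloxy)-2,4-dimethoxyphenyl]-2-methoxy-3-oxopropanoate (racemic) | CCOC(=O)C(OC)C(=O)c1cc(OCc2ccccc2)c(OC)cc1OC | intermediate
15 | 3-[5-(benzyloxy)-2,4-dimethoxyphenyl]-2-methoxy-3-oxoprop-1-en-1-one (acylketene, not isolated) | COC(=C=O)C(=O)c1cc(OCc2ccccc2)c(OC)cc1OC | intermediate
16 | 1-[4-(benzyloxy)-2,6-dihydroxy-3,5-dimethoxyphenyl]-3-[5-(benzyloxy)-2,4-dimethoxyphenyl]-2-methoxypropane-1,3-dione (racemic, not isolated) | COC(C(=O)c1cc(OCc2ccccc2)c(OC)cc1OC)C(=O)c1c(O)c(OC)c(OCc2ccccc2)c(OC)c1O | intermediate
17 | 7-(benzyloxy)-2-[5-(benzyloxy)-2,4-dimethoxyphenyl]-5-hydroxy-3,6,8-trimethoxy-4H-chromen-4-one | COc1cc(OC)c(-c2oc3c(OC)c(OCc4ccccc4)c(OC)c(O)c3c(=O)c2OC)cc1OCc1ccccc1 | intermediate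
18 | 5,7-dihydroxy-2-(5-hydroxy-2,4-dimethoxyphenyl)-3,6,8-trimethoxy-4H-chromen-4-one | COc1cc(OC)c(-c2oc3c(OC)c(O)c(OC)c(O)c3c(=O)c2OC)cc1O | target

**Step count**
Total: 11 steps. Longest linear sequence: 7 steps (steps 5, 6, 7, 8, 9, 10 and 11, from 2,4-dimethoxybenzaldehyde 6).

**Steps most likely to fail**

Step 10 (the proposed new method). The ketene may dimerise, or be hydrated by the water of condensation and decarboxylate, faster than it acylates carbon; trapping at oxygen may fail to funnel to the C-acylated product; a benzyl group may be lost thermally. The fallback uses known chemistry, sets out from resorcinol 5 and aldehyde 11, and comes back to the route at diketone 16 and then 17. Houben-Hoesch acylation of 5 with methoxyacetonitrile (ZnCl2, HCl gas, Et2O, 0 °C) would give 1-[4-(benzyloxy)-2,6-dihydroxy-3,5-dimethoxyphenyl]-2-methoxyethan-1-iminium chloride F1, which warm water would hydrolyse to 1-[4-(benzyloxy)-2,6-dihydroxy-3,5-dimethoxyphenyl]-2-methoxyethan-1-one F2. In parallel, Pinnick oxidation of 11 (NaClO2, NaH2PO4, 2-methyl-2-butene, tBuOH/H2O) would give 5-(benzyloxy)-2,4-dimethoxybenzoic acid F3, and oxalyl chloride with catalytic DMF would turn it into 5-(benzyloxy)-2,4-dimethoxybenzoyl chloride F4. Deprotonation of F2 with LiN(SiMe3)2 (about 4.5 equiv, THF, −78 °C) and C-aroylation of the enolate with F4, a Baker-Venkataraman-type 1,3-diketone synthesis, would give diketone 16, this time isolated. Cyclodehydration with catalytic H2SO4 in AcOH at 60 °C would then return 17.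

Step 3. The double borylation may stall after the first C-B bond is formed, or the hindered, electron-rich ring may undergo protodebromination. The fallback sets out from dibromide 3 and comes back at resorcinol 5, bypassing boron altogether: palladium-catalysed hydroxylation of both C-Br bonds with KOH (Pd2(dba)3, tBuXPhos, dioxane/H2O, 100 °C, Ar, then acid). No further compound arises on this path (F0).

Step 4. The very electron-rich resorcinol may be over-oxidised by alkaline peroxide or by air during work-up. The fallback sets out from dibromide 3 and comes back at resorcinol 5 without any oxidant. Palladium-catalysed C-O coupling with NaOtBu (Pd(OAc)2, tBuXPhos, toluene, 100 °C) would give 3-(benzyloxy)-1,5-di-tert-butoxy-2,4-dimethoxybenzene F5, which can be purified and stored. Brief treatment with CF3CO2H in CH2Cl2 at 0 °C would then release 5 with loss of 2-methylpropene, directly before step 10.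

**Further compounds**
F1 | step 10 | 1-[4-(benzyloxy)-2,6-dihydroxy-3,5-dimethoxyphenyl]-2-methoxyethan-1-iminium chloride | COCC(=[NH2+])c1c(O)c(OC)c(OCc2ccccc2)c(OC)c1O.[Cl-]
F2 | step 10 | 1-[4-(benzyloxy)-2,6-dihydroxy-3,5-dimethoxyphenyl]-2-methoxyethan-1-one | COCC(=O)c1c(O)c(OC)c(OCc2ccccc2)c(OC)c1O
F3 | step 10 | 5-(benzyloxy)-2,4-dimethoxybenzoic acid | COc1cc(OC)c(OCc2ccccc2)cc1C(=O)O
F4 | step 10 | 5-(benzyloxy)-2,4-dimethoxybenzoyl chloride | COc1cc(OC)c(OCc2ccccc2)cc1C(=O)Cl
F0 | step 3 | none | none
F5 | step 4 | 3-(benzyloxy)-1,5-di-tert-butoxy-2,4-dimethoxybenzene | COc1c(OC(C)(C)C)cc(OC(C)(C)C)c(OC)c1OCc1ccccc1
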